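**Strategy.** The isoflavan is cut at the C3 methine of ring C, which carries three carbon groups: benzylic C4 (attached to ring A), C1' of ring B and C2. C3 is built on boron from dichloromethane: one homologation of a ring A benzylboronic ester of (R,R)-1,2-dicyclohexylethane-1,2-diol joins C3 to C4, and an invertive aryl transfer from the ring B Grignard reagent joins C3 to C1' and fixes (R)-C3. The boron left on C3 then takes up C2 with retention. The precursor holds the whole of ring A: C5 methoxy, C6 prenyl, O7 as a triisopropylsilyl ether and the future O1 as a methoxymethyl ether.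

Key step: step 10

**Remarks on the chemistry**
- Assumption on the sense of induction: an (R,R)-diol boronic ester is taken to give the (S)-α-chloro boronic ester, as is established for this homologation. Invertive aryl transfer then gives (R) at the boron-bearing carbon, which becomes (3R) in the chroman.
- Abbreviations: ring A aryl = 2-methoxy-6-(methoxymethoxy)-3-(3-methylbut-2-enyl)-4-(triisopropylsilyloxy)phenyl; ring B aryl = 2-methoxy-4-(triisopropylsilyloxy)phenyl; TIPS = triisopropylsilyl; MOM = methoxymethyl; pin = pinacolato.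
- Protecting groups: O7 and O4' are TIPS ethers, removed by fluoride at the end, so the prenyl group never meets acid next to a free phenol. The future O1 is a MOM ether, removed by dilute acid while O7 is still silylated. Fluoride is therefore avoided on the way to the precursor.
- Regiochemistry of ring A is fixed by symmetry (steps 1 and 2) and by mechanism (step 4), not by competition between similar hydroxyls.

**Route**

Step 1
Reactants: 1 2,4,6-trihydroxybenzaldehyde
Product: 2 2,6-dihydroxy-4-(triisopropylsilyloxy)benzaldehyde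
Conditions: TIPSCl (1.0 equiv), imidazole, DMF, 0 °C
Reagents that add atoms: triisopropylsilyl chloride CC(C)[Si](Cl)(C(C)C)C(C)C
Why: Selective O-silylation: the 4-hydroxyl is the only one not hydrogen-bonded to the formyl group and is the most acidic, so one equivalent of the bulky silyl chloride should take it and leave a symmetric 2,6-diol.

Step 2
Reactants: 2 2,6-dihydroxy-4-(triisopropylsilyloxy)benzaldehyde
Product: 3 2-hydroxy-6-(methoxymethoxy)-4-(triisopropylsilyloxy)benzaldehyde
Conditions: MOMCl (1.05 equiv), i-Pr2NEt, CH2Cl2, 0 → 20 °C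
Reagents that add atoms: chloromethyl methyl ether COCCl
Why: Williamson-type etherification: the two hydroxyls are equivalent by symmetry, so only one monoether can form, and the last hydroxyl is then locked in a hydrogen bond to the aldehyde and should react far more slowly.

Step 3
Reactants: 3 2-hydroxy-6-(methoxymethoxy)-4-(triisopropylsilyloxy)benzaldehyde; 4 tert-butyl 2-methylbut-3-en-2-yl carbonate
Product: 5 2-(methoxymethoxy)-6-(2-methylbut-3-en-2-yloxy)-4-(triisopropylsilyloxy)benzaldehyde
Conditions: Pd(PPh3)4 (2 mol %), THF, 0 → 20 °C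
Reagents that add atoms: none
Why: Tsuji–Trost O-allylation: the carbonate ionises to a 1,1-dimethylallyl palladium complex with loss of CO2, and the phenoxide formed by the tert-butoxide attacks the more substituted allyl terminus under kinetic control to give the tertiary aryl ether.

Step 4
Reactants: 5 2-(methoxymethoxy)-6-(2-methylbut-3-en-2-yloxy)-4-(triisopropylsilyloxy)benzaldehyde
Product: 6 2-hydroxy-6-(methoxymethoxy)-3-(3-methylbut-2-enyl)-4-(triisopropylsilyloxy)benzaldehyde
Conditions: PhMe, 120 °C (sealed tube)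
Reagents that add atoms: none
Why: Aromatic Claisen rearrangement: the [3,3] shift can end productively only at C3, the single unsubstituted ortho carbon, and tautomerisation of the dienone gives the ortho-prenyl phenol with the position fixed by the mechanism.

Step 5
Reactants: 6 2-hydroxy-6-(methoxymethoxy)-3-(3-methylbut-2-enyl)-4-(triisopropylsilyloxy)benzaldehyde
Product: 7 2-methoxy-6-(methoxymethoxy)-3-(3-methylbut-2-enyl)-4-(triisopropylsilyloxy)benzaldehyde
Conditions: MeI, K2CO3, acetone, 50 °C
Reagents that add atoms: iodomethane CI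
Why: Williamson methylation of the one free, chelated phenol; anhydrous carbonate in acetone should leave the aryl silyl ether and the acetal untouched.

Step 6
Reactants: 7 2-methoxy-6-(methoxymethoxy)-3-(3-methylbut-2-enyl)-4-(triisopropylsilyloxy)benzaldehyde
Product: 8 (E)-N'-[(ring A aryl)methylidene]-4-methylbenzenesulfonohydrazide
Conditions: TsNHNH2, MeOH, 50 °C
Reagents that add atoms: 4-methylbenzenesulfonohydrazide Cc1ccc(cc1)S(=O)(=O)NN
Why: Condensation of the aldehyde with the sulfonyl hydrazide to the tosylhydrazone, which needs no added acid and so spares the MOM ether.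

Step 7
Reactants: 8 (E)-N'-[(ring A aryl)methylidene]-4-methylbenzenesulfonohydrazide
Product: 11 2-[(ring A aryl)methyl]-4,4,5,5-tetramethyl-1,3,2-dioxaborolane, via aryldiazomethane 9 (not isolated), via geminal bis(boronate) 10 (not isolated)
Conditions: B2pin2, NaH, MeOH (additive), PhMe, 110 °C
Reagents that add atoms: bis(pinacolato)diboron CC1(C)OB(OC1(C)C)B1OC(C)(C)C(C)(C)O1
Why: Reductive borylation of a tosylhydrazone: Bamford–Stevens loss of sulfinate gives the aryldiazomethane, its carbon adds to the diboron, a 1,2-boryl shift with loss of N2 gives the geminal bis(boronate), and methoxide-assisted protodeboronation of one boryl group leaves the benzylboronic ester.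

Step 8
Reactants: 11 2-[(ring A aryl)methyl]-4,4,5,5-tetramethyl-1,3,2-dioxaborolane; 12 (R,R)-1,2-dicyclohexylethane-1,2-diol
Product: 14 (4R,5R)-4,5-dicyclohexyl-2-[(ring A aryl)methyl]-1,3,2-dioxaborolane, via benzylboronic acid 13 (not isolated)
Conditions: NaIO4, NH4OAc, acetone/H2O, 20 °C; extractive work-up; then 12, MgSO4, Et2O, 20 °C
Reagents that add atoms: none
Why: Oxidative unmasking of a pinacol boronate followed by esterification: periodate destroys the pinacol released in the hydrolysis equilibrium and so drives the ester to the boronic acid, which condenses with the diol under dehydration without touching the diol stereocentres or the silyl ether.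

Step 9
Reactants: 15 4-bromo-3-methoxyphenol
Product: 16 (4-bromo-3-methoxyphenoxy)triisopropylsilane
Conditions: TIPSCl, imidazole, DMF, 20 °C
Reagents that add atoms: triisopropylsilyl chloride CC(C)[Si](Cl)(C(C)C)C(C)C
Why: O-silylation of the phenol, so that the Grignard reagent made from this bromide carries no acidic proton.

Step 10
Reactants: 14 (4R,5R)-4,5-dicyclohexyl-2-[(ring A aryl)methyl]-1,3,2-dioxaborolane; 16 (4-bromo-3-methoxyphenoxy)triisopropylsilane
Product: 19 (4R,5R)-4,5-dicyclohexyl-2-[(1R)-2-(ring A aryl)-1-(ring B aryl)ethyl]-1,3,2-dioxaborolane, via α-chloro boronic ester 17 (not isolated), via arylmagnesium bromide 18 (not isolated)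
Conditions: CH2Cl2, n-BuLi, THF, −100 °C, then 14; ZnCl2 (anhydrous), −100 → 20 °C; then 18 (from 16, Mg, THF, 40 °C; excess), −78 → 20 °C
Reagents that add atoms: dichloromethane (used as dichloromethyllithium) ClCCl
Why: Dichloromethyllithium adds to boron to give a borate, and ZnCl2 assists departure of one of the two diastereotopic chlorides while the benzyl group migrates from boron to carbon, which forms C3–C4 and gives the (S)-α-chloro boronic ester 17. The aryl Grignard reagent 18 then adds to boron and its aryl group shifts to C3 anti to the remaining chloride, which forms C3–C1' with inversion and gives (R)-19. The closest known reaction type is the Matteson asymmetric homologation of diol boronic esters with dichloromethyllithium followed by Grignard displacement, which is established for benzylboronic esters. No ring is closed. The new stereocentre C3 is controlled by the (R,R)-diol on boron, whose twofold symmetry makes both faces of the borate equivalent and whose cyclohexyl groups decide, in the zinc-bound transition state, which chloride leaves. The step needs carbon and not oxygen migration, no chloride-induced epimerisation of 17, and attack of 18 at boron only; ZnCl2 as chloride scavenger, low temperature, immediate use of 17 and a fully etherified substrate without acidic hydrogen should secure these.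

Step 11
Reactants: 19 (4R,5R)-4,5-dicyclohexyl-2-[(1R)-2-(ring A aryl)-1-(ring B aryl)ethyl]-1,3,2-dioxaborolane
Product: 21 (2R)-3-(ring A aryl)-2-(ring B aryl)propan-1-ol, via homologated boronic ester 20 (not isolated)
Conditions: ICH2Cl, n-BuLi, THF, −78 → 20 °C; then NaBO3·4H2O, THF/H2O, 20 °C
Reagents that add atoms: chloroiodomethane ClCI; sodium perborate (NaBO3·4H2O) [Na+].[O-]OB=O
Why: Matteson homologation with chloromethyllithium made in the flask by iodine–lithium exchange: the borate rearranges with migration of C3 under retention to place C2 between C3 and boron, and perborate oxidation of the primary C–B bond then gives the alcohol without touching C3.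

Step 12
Reactants: 21 (2R)-3-(ring A aryl)-2-(ring B aryl)propan-1-ol
Product: 22 (2R)-3-[6-hydroxy-2-methoxy-3-(3-methylbut-2-enyl)-4-(triisopropylsilyloxy)phenyl]-2-(ring B aryl)propan-1-ol
Conditions: HCl (about 1 M), MeOH/THF, 40 °C
Reagents that add atoms: none
Why: Acid-catalysed acetal methanolysis of the phenolic MOM ether; aryl TIPS ethers resist dilute acid and the prenyl group has no free ortho hydroxyl with which it could cyclise.

Step 13
Reactants: 22 (2R)-3-[6-hydroxy-2-methoxy-3-(3-methylbut-2-enyl)-4-(triisopropylsilyloxy)phenyl]-2-(ring B aryl)propan-1-ol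
Product: 23 (3R)-5-methoxy-3-[2-methoxy-4-(triisopropylsilyloxy)phenyl]-6-(3-methylbut-2-enyl)-7-(triisopropylsilyloxy)chroman
Conditions: PPh3, DIAD, THF (dilute), 0 → 20 °C
Reagents that add atoms: none
Why: Intramolecular Mitsunobu etherification: the primary alcohol is activated as its alkoxyphosphonium salt and displaced by the ring A phenoxide in a 6-exo-tet closure that forms O1–C2 and leaves C3 untouched.

Step 14
Reactants: 23 (3R)-5-methoxy-3-[2-methoxy-4-(triisopropylsilyloxy)phenyl]-6-(3-methylbut-2-enyl)-7-(triisopropylsilyloxy)chroman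
Product: 24 (3R)-3-(4-hydroxy-2-methoxyphenyl)-5-methoxy-6-(3-methylbut-2-enyl)chroman-7-ol
Conditions: TBAF, AcOH, THF, 0 → 20 °C
Reagents that add atoms: none
Why: Fluoride-induced cleavage of both aryl silyl ethers, buffered with acetic acid so that the phenoxides are protonated at once and the prenyl group meets neither strong acid nor strong base.

**Compound list**

1 | 2,4,6-trihydroxybenzaldehyde | O=Cc1c(O)cc(O)cc1O | starting material
2 | 2,6-dihydroxy-4-(triisopropylsilyloxy)benzaldehyde | O=Cc1c(O)cc(O[Si](C(C)C)(C(C)C)C(C)C)cc1O | intermediate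
3 | 2-hydroxy-6-(methoxymethoxy)-4-(triisopropylsilyloxy)benzaldehyde | COCOc1cc(O[Si](C(C)C)(C(C)C)C(C)C)cc(O)c1C=O | intermediate
4 | tert-butyl 2-methylbut-3-en-2-yl carbonate | C=CC(C)(C)OC(=O)OC(C)(C)C | starting material
5 | 2-(methoxymethoxy)-6-(2-methylbut-3-en-2-yloxy)-4-(triisopropylsilyloxy)benzaldehyde | COCOc1cc(O[Si](C(C)C)(C(C)C)C(C)C)cc(OC(C)(C)C=C)c1C=O | intermediate
6 | 2-hydroxy-6-(methoxymethoxy)-3-(3-methylbut-2-enyl)-4-(triisopropylsilyloxy)benzaldehyde | COCOc1cc(O[Si](C(C)C)(C(C)C)C(C)C)c(CC=C(C)C)c(O)c1C=O | intermediate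
7 | 2-methoxy-6-(methoxymethoxy)-3-(3-methylbut-2-enyl)-4-(triisopropylsilyloxy)benzaldehyde | COCOc1cc(O[Si](C(C)C)(C(C)C)C(C)C)c(CC=C(C)C)c(OC)c1C=O | intermediate
8 | (E)-tosylhydrazone of 7 | COCOc1cc(O[Si](C(C)C)(C(C)C)C(C)C)c(CC=C(C)C)c(OC)c1/C=N/NS(=O)(=O)c1ccc(C)cc1 | intermediate
9 | (ring A aryl)diazomethane | COCOc1cc(O[Si](C(C)C)(C(C)C)C(C)C)c(CC=C(C)C)c(OC)c1C=[N+]=[N-] | intermediate
10 | geminal bis(pinacol boronate) of the ring A benzyl carbon | COCOc1cc(O[Si](C(C)C)(C(C)C)C(C)C)c(CC=C(C)C)c(OC)c1C(B1OC(C)(C)C(C)(C)O1)B1OC(C)(C)C(C)(C)O1 | intermediate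
11 | ring A benzylboronic acid pinacol ester | COCOc1cc(O[Si](C(C)C)(C(C)C)C(C)C)c(CC=C(C)C)c(OC)c1CB1OC(C)(C)C(C)(C)O1 | intermediate
12 | (R,R)-1,2-dicyclohexylethane-1,2-diol | O[C@H](C1CCCCC1)[C@H](O)C1CCCCC1 | starting material
13 | ring A benzylboronic acid | COCOc1cc(O[Si](C(C)C)(C(C)C)C(C)C)c(CC=C(C)C)c(OC)c1CB(O)O | intermediate
14 | (4R,5R)-4,5-dicyclohexyl-2-[(ring A aryl)methyl]-1,3,2-dioxaborolane | COc1c(CB2O[C@H](C3CCCCC3)[C@@H](C3CCCCC3)O2)c(OCOC)cc(O[Si](C(C)C)(C(C)C)C(C)C)c1CC=C(C)C | intermediate
15 | 4-bromo-3-methoxyphenol | COc1cc(O)ccc1Br | starting material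
16 | (4-bromo-3-methoxyphenoxy)triisopropylsilane | COc1cc(O[Si](C(C)C)(C(C)C)C(C)C)ccc1Br | intermediate
17 | (4R,5R)-2-[(1S)-1-chloro-2-(ring A aryl)ethyl]-4,5-dicyclohexyl-1,3,2-dioxaborolane | COc1c(C[C@@H](Cl)B2O[C@H](C3CCCCC3)[C@@H](C3CCCCC3)O2)c(OCOC)cc(O[Si](C(C)C)(C(C)C)C(C)C)c1CC=C(C)C | intermediate
18 | [2-methoxy-4-(triisopropylsilyloxy)phenyl]magnesium bromide | COc1cc(O[Si](C(C)C)(C(C)C)C(C)C)ccc1[Mg]Br | intermediate
19 | (4R,5R)-4,5-dicyclohexyl-2-[(1R)-2-(ring A aryl)-1-(ring B aryl)ethyl]-1,3,2-dioxaborolane | COc1cc(O[Si](C(C)C)(C(C)C)C(C)C)ccc1[C@@H](Cc1c(OC)c(CC=C(C)C)c(O[Si](C(C)C)(C(C)C)C(C)C)cc1OCOC)B1O[C@H](C2CCCCC2)[C@@H](C2CCCCC2)O1 | intermediate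
20 | (4R,5R)-4,5-dicyclohexyl-2-[(2R)-3-(ring A aryl)-2-(ring B aryl)propyl]-1,3,2-dioxaborolane | COc1cc(O[Si](C(C)C)(C(C)C)C(C)C)ccc1[C@@H](Cc1c(OC)c(CC=C(C)C)c(O[Si](C(C)C)(C(C)C)C(C)C)cc1OCOC)CB1O[C@H](C2CCCCC2)[C@@H](C2CCCCC2)O1 | intermediate
21 | (2R)-3-(ring A aryl)-2-(ring B aryl)propan-1-ol | COc1cc(O[Si](C(C)C)(C(C)C)C(C)C)ccc1[C@@H](Cc1c(OC)c(CC=C(C)C)c(O[Si](C(C)C)(C(C)C)C(C)C)cc1OCOC)CO | intermediate
22 | (2R)-3-[6-hydroxy-2-methoxy-3-(3-methylbut-2-enyl)-4-(triisopropylsilyloxy)phenyl]-2-(ring B aryl)propan-1-ol | COc1cc(O[Si](C(C)C)(C(C)C)C(C)C)ccc1[C@@H](Cc1c(OC)c(CC=C(C)C)c(O[Si](C(C)C)(C(C)C)C(C)C)cc1O)CO | intermediate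
23 | (3R)-5-methoxy-3-[2-methoxy-4-(triisopropylsilyloxy)phenyl]-6-(3-methylbut-2-enyl)-7-(triisopropylsilyloxy)chroman | COc1cc(O[Si](C(C)C)(C(C)C)C(C)C)ccc1[C@@H]1COc2cc(O[Si](C(C)C)(C(C)C)C(C)C)c(CC=C(C)C)c(OC)c2C1 | intermediate
24 | (3R)-3-(4-hydroxy-2-methoxyphenyl)-5-methoxy-6-(3-methylbut-2-enyl)chroman-7-ol | COc1cc(O)ccc1[C@@H]1COc2cc(O)c(CC=C(C)C)c(OC)c2C1 | target

**Step count**

Total: 14 steps. Longest linear sequence: 13 steps (steps 1–8 and 10–14, from 1 to 24); step 9 is the one-step ring B branch.

**Steps most likely to fail**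

1. Step 10. What may go wrong: slow or incomplete aryl migration from the hindered ortho-methoxyaryl borate, chloride-induced epimerisation of the α-chloro boronic ester before the Grignard reagent arrives, or oxygen instead of carbon migration. Fallback: the C3 centre would be set by reagent-controlled lithiation–borylation in place of diol control. It sets out from 11 and 16 and comes back to the route at 21. Pinacol ester 11 would be homologated with chloromethyllithium to the 2-(ring A aryl)ethylboronic ester F1, oxidised with NaBO3·4H2O to the 2-(ring A aryl)ethanol F2, and acylated with N,N-diisopropylcarbamoyl chloride to the carbamate F3. Bromide 16 would give, by bromine–lithium exchange with n-BuLi and trapping with 2-isopropoxy-4,4,5,5-tetramethyl-1,3,2-dioxaborolane, the ring B aryl pinacol boronate F4. Deprotonation of F3 with s-BuLi and (−)-sparteine in Et2O at −78 °C should give the (S)-lithiated carbamate. Borylation with F4 under retention and 1,2-aryl shift with inversion (MgBr2·OEt2, warming) should give the (R)-1,2-diarylethyl pinacol boronate F5. Homologation with chloromethyllithium to the primary pinacol boronate F6 and perborate oxidation, as in step 11, would give 21.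

2. Step 7. What may go wrong: decay of the aryldiazomethane to azine or stilbene before the diboron captures it, partial loss of the silyl ether under the hot basic conditions, or incomplete protodeboronation of the geminal bis(boronate). Fallback: cross-coupling in place of diazo chemistry. It sets out from 7 and comes back at 11. Reduction of 7 with NaBH4 in MeOH would give the ring A benzyl alcohol F7. MsCl, Et3N and LiCl in THF at 0 °C would give the ring A benzyl chloride F8, used at once. Miyaura borylation of F8 with B2pin2 (Pd(dba)2, tris(4-methoxyphenyl)phosphine, KOAc, PhMe, 50 °C) would give 11.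

3. Step 3. What may go wrong: sluggish O-allylation of the chelated phenol, or re-ionisation of the tertiary allyl aryl ether by the palladium catalyst with drift to the linear prenyl ether, which would give the wrong Claisen product. Fallback: the tertiary ether would be built without a π-allyl intermediate. It sets out from 3 and comes back at 5. Alkylation of 3 with 3-chloro-3-methylbut-1-yne (K2CO3, KI, CuI as catalyst, acetone, 50 °C) would give the 1,1-dimethylpropargyl ether F9. Semi-hydrogenation (H2, Pd/CaCO3 poisoned with Pb(OAc)2, quinoline, EtOAc) would give 5.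

Further compounds
F1 | step 10 | 2-[2-(ring A aryl)ethyl]-4,4,5,5-tetramethyl-1,3,2-dioxaborolane | COCOc1cc(O[Si](C(C)C)(C(C)C)C(C)C)c(CC=C(C)C)c(OC)c1CCB1OC(C)(C)C(C)(C)O1
F2 | step 10 | 2-(ring A aryl)ethanol | COCOc1cc(O[Si](C(C)C)(C(C)C)C(C)C)c(CC=C(C)C)c(OC)c1CCO
F3 | step 10 | 2-(ring A aryl)ethyl N,N-diisopropylcarbamate | COCOc1cc(O[Si](C(C)C)(C(C)C)C(C)C)c(CC=C(C)C)c(OC)c1CCOC(=O)N(C(C)C)C(C)C
F4 | step 10 | 2-[2-methoxy-4-(triisopropylsilyloxy)phenyl]-4,4,5,5-tetramethyl-1,3,2-dioxaborolane | COc1cc(O[Si](C(C)C)(C(C)C)C(C)C)ccc1B1OC(C)(C)C(C)(C)O1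
F5 | step 10 | 2-[(1R)-2-(ring A aryl)-1-(ring B aryl)ethyl]-4,4,5,5-tetramethyl-1,3,2-dioxaborolane | COc1cc(O[Si](C(C)C)(C(C)C)C(C)C)ccc1[C@@H](Cc1c(OC)c(CC=C(C)C)c(O[Si](C(C)C)(C(C)C)C(C)C)cc1OCOC)B1OC(C)(C)C(C)(C)O1
F6 | step 10 | 2-[(2R)-3-(ring A aryl)-2-(ring B aryl)propyl]-4,4,5,5-tetramethyl-1,3,2-dioxaborolane | COc1cc(O[Si](C(C)C)(C(C)C)C(C)C)ccc1[C@@H](Cc1c(OC)c(CC=C(C)C)c(O[Si](C(C)C)(C(C)C)C(C)C)cc1OCOC)CB1OC(C)(C)C(C)(C)O1
F7 | step 7 | (ring A aryl)methanol | COCOc1cc(O[Si](C(C)C)(C(C)C)C(C)C)c(CC=C(C)C)c(OC)c1CO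
F8 | step 7 | (ring A aryl)methyl chloride | COCOc1cc(O[Si](C(C)C)(C(C)C)C(C)C)c(CC=C(C)C)c(OC)c1CCl
F9 | step 3 | 2-(methoxymethoxy)-6-(2-methylbut-3-yn-2-yloxy)-4-(triisopropylsilyloxy)benzaldehyde | COCOc1cc(O[Si](C(C)C)(C(C)C)C(C)C)cc(OC(C)(C)C#C)c1C=O
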